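**Strategy.** Everything rests on cutting the methylene bridge between the bridging CH2, kept on ring A (the butanoyl/methoxy ring), and the ring carbon of ring B (the propanoyl ring) that lies between two hydroxyls. The key step exploits the free C6–OH of ring A, ortho to the bridging carbon: it allows a benzylic dimethylamine on that CH2 to be expelled as an ortho-quinone methide. This electrophile is captured by the single unsubstituted, doubly OH-flanked carbon of ring B through C-alkylation. One protecting-group-free operation joins both fully functionalised acylphloroglucinols. The precursor is the 5-(dimethylaminomethyl) Mannich base of aspidinol, partnered with 2,4,6-trihydroxy-3-methylpropiophenone.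

Key step: step 5

Assumption: the target has no stereocentre and no configurationally stable axis (it is achiral), so the compound itself is the single stereoisomer and no step has to control configuration.

Step 1
Reactants: 1 2-methylphloroglucinol (2-methylbenzene-1,3,5-triol); 2 butanoyl chloride
Product: 3 1-(2,4,6-trihydroxy-3-methylphenyl)butan-1-one
Conditions: AlCl3 (3.5 equiv), PhNO2/CH2Cl2, 0 °C → rt; ice/aq. HCl
Reagents that add atoms: none
Why: Friedel–Crafts C-acylation of the strongly activated triol: the two unsubstituted ring carbons of 1 are equivalent by symmetry, any aryl ester formed first is carried to the ketone by Fries rearrangement under AlCl3, and the aluminium-chelated ketone deactivates the ring against a second acylation.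

Step 2
Reactants: 3 1-(2,4,6-trihydroxy-3-methylphenyl)butan-1-one
Product: 4 1-(2,6-dihydroxy-4-methoxy-3-methylphenyl)butan-1-one (aspidinol)
Conditions: Me2SO4 (1.0 equiv), K2CO3 (1.0 equiv), acetone, 0 °C → rt
Reagents that add atoms: dimethyl sulfate, COS(=O)(=O)OC
Why: Williamson-type O-methylation with a hard electrophile: the 4-OH para to the ketone is the most acidic hydroxyl and lies outside the hydrogen-bonded chelate that ties the ortho hydroxyls to the C=O, so one equivalent of base and Me2SO4 should methylate it in preference to the 2- and 6-OH and to the free ring carbon.

Step 3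
Reactants: 4 1-(2,6-dihydroxy-4-methoxy-3-methylphenyl)butan-1-one (aspidinol)
Product: 5 1-[3-[(dimethylamino)methyl]-2,6-dihydroxy-4-methoxy-5-methylphenyl]butan-1-one
Conditions: Eschenmoser's salt (1.2 equiv), K2CO3 (1.2 equiv), MeCN, 0 °C → rt; pH 7 buffer work-up
Reagents that add atoms: N,N-dimethylmethyleneiminium iodide (Eschenmoser's salt), C=[N+](C)C.[I-]
Why: Mannich aminomethylation (electrophilic aromatic substitution by a preformed iminium ion) at C5, the only unsubstituted ring carbon, which is activated by the ortho and para hydroxyls and the ortho methoxy group; the excess of preformed iminium should consume 4 before the product can pass its CH2 to a second arene.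

Step 4
Reactants: 1 2-methylphloroglucinol (2-methylbenzene-1,3,5-triol); 6 propanoyl chloride
Product: 7 1-(2,4,6-trihydroxy-3-methylphenyl)propan-1-one
Conditions: AlCl3 (3.5 equiv), PhNO2/CH2Cl2, 0 °C → rt; ice/aq. HCl
Reagents that add atoms: none
Why: Friedel–Crafts C-acylation as in step 1, the two free ring positions of 1 again being equivalent and the chelated product ketone resisting over-acylation.

Step 5
Reactants: 5 1-[3-[(dimethylamino)methyl]-2,6-dihydroxy-4-methoxy-5-methylphenyl]butan-1-one; 7 1-(2,4,6-trihydroxy-3-methylphenyl)propan-1-one
Product: 9 1-[2,6-dihydroxy-4-methoxy-3-methyl-5-[(2,4,6-trihydroxy-3-methyl-5-propanoylphenyl)methyl]phenyl]butan-1-one, via ortho-quinone methide 8 (not isolated)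
Conditions: 7 (1.5 equiv), 1,4-dioxane, 100 °C, N2 sweep
Reagents that add atoms: none
Why: Thermal loss of dimethylamine from the zwitterionic form of 5 (the C6–OH passes its proton to nitrogen, then E1cB-type elimination) should give ortho-quinone methide 8, whose exocyclic CH2 is attacked in a Michael-type Friedel–Crafts alkylation by the only unsubstituted ring carbon of 7, and tautomerisation of the resulting dienones restores both aromatic rings. The closest known reaction type is the Mannich-base (ortho-quinone methide) alkylation of phenols and 1,3-dicarbonyl compounds, as used for unsymmetrical methylene-bridged acylphloroglucinols. No ring is closed and no stereocentre is formed. The step needs cross- over homo-coupling and C- over O-alkylation: 8 carries no free nucleophilic ring carbon and 7 carries exactly one, 7 is used in excess, and any benzyl aryl ether formed at oxygen can revert to 8 under the thermal conditions. Sweeping out the volatile amine with nitrogen keeps the medium close to neutral and so should limit base-promoted exchange of the methylene bridge.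

**Compound list**

1 | 2-methylbenzene-1,3,5-triol (2-methylphloroglucinol) | Cc1c(O)cc(O)cc1O | starting material
2 | butanoyl chloride | CCCC(Cl)=O | starting material
3 | 1-(2,4,6-trihydroxy-3-methylphenyl)butan-1-one | CCCC(=O)c1c(O)c(C)c(O)cc1O | intermediate
4 | 1-(2,6-dihydroxy-4-methoxy-3-methylphenyl)butan-1-one (aspidinol) | CCCC(=O)c1c(O)c(C)c(OC)cc1O | intermediate
5 | 1-[3-[(dimethylamino)methyl]-2,6-dihydroxy-4-methoxy-5-methylphenyl]butan-1-one | CCCC(=O)c1c(O)c(C)c(OC)c(CN(C)C)c1O | intermediate
6 | propanoyl chloride | CCC(Cl)=O | starting material
7 | 1-(2,4,6-trihydroxy-3-methylphenyl)propan-1-one | CCC(=O)c1c(O)c(C)c(O)cc1O | intermediate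
8 | 2-butanoyl-3-hydroxy-5-methoxy-4-methyl-6-methylidenecyclohexa-2,4-dien-1-one (ortho-quinone methide) | CCCC(=O)C1=C(O)C(C)=C(OC)C(=C)C1=O | intermediate
9 | 1-[2,6-dihydroxy-4-methoxy-3-methyl-5-[(2,4,6-trihydroxy-3-methyl-5-propanoylphenyl)methyl]phenyl]butan-1-one | CCCC(=O)c1c(O)c(C)c(OC)c(Cc2c(O)c(C)c(O)c(C(=O)CC)c2O)c1O | target

**Step count and risks**

Total step count: 5. Longest linear sequence: 4 steps (steps 1, 2, 3 and 5); step 4 is a one-step branch.

Steps most likely to fail:

1. Step 5. The methylene bridge may exchange at 100 °C in the presence of the released amine (fragmentation of the product back to a quinone methide and recombination), scrambling the two rings into symmetric dimers; amine loss may also be sluggish at a temperature the free phenols tolerate. Fallback: setting out from 5, N-methylation with MeI in acetone at rt should give the quaternary salt (3-butanoyl-2,4-dihydroxy-6-methoxy-5-methylphenyl)methyl-trimethylammonium iodide F1. Stirring F1 with 7 and NaHCO3 in aqueous MeCN at rt should expel trimethylamine and regenerate 8 at a temperature too low for bridge exchange, and capture by 7 comes back to the route at 9.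

2. Step 2. Methylation may continue onto a chelated ortho hydroxyl, discriminate poorly between the three hydroxyls, or take place on the free ring carbon. Fallback: setting out from 3, exhaustive O-methylation (excess Me2SO4, K2CO3, acetone, reflux) should give 1-(2,4,6-trimethoxy-3-methylphenyl)butan-1-one F2. Chelation-directed cleavage of the two methoxy groups ortho to the ketone with BCl3 (excess, CH2Cl2, −78 °C → rt) should leave the para methoxy group untouched and comes back to the route at 4.

3. Step 3. The newly formed benzylic amine may lose dimethylamine while unreacted 4 is still present, so that its CH2 is transferred to a second molecule of 4 and a symmetric diarylmethane forms. Fallback: setting out from 4, Rieche formylation (Cl2CHOMe, TiCl4, CH2Cl2, −20 → 0 °C; aq. HCl) should give 3-butanoyl-2,4-dihydroxy-6-methoxy-5-methylbenzaldehyde F3, in which the one-carbon unit cannot alkylate an arene. Reductive amination of F3 (Me2NH, NaBH(OAc)3, 1,2-dichloroethane, rt) comes back to the route at 5.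

**Further compounds**

F1 | step 5 | (3-butanoyl-2,4-dihydroxy-6-methoxy-5-methylphenyl)methyl-trimethylammonium iodide | CCCC(=O)c1c(O)c(C)c(OC)c(C[N+](C)(C)C)c1O.[I-]
F2 | step 2 | 1-(2,4,6-trimethoxy-3-methylphenyl)butan-1-one | CCCC(=O)c1c(OC)c(C)c(OC)cc1OC
F3 | step 3 | 3-butanoyl-2,4-dihydroxy-6-methoxy-5-methylbenzaldehyde | CCCC(=O)c1c(O)c(C)c(OC)c(C=O)c1O
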